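## Structural features

The target 15 is a cyclohex-2-en-1-one: C1 is the carbonyl, C2=C3 the alkene, C4 carries OMe, C5 is a methylene, and C6 is an all-carbon quaternary stereocentre. C6 bears an allyl group and the side chain C7H(CH3)–C8H(OH)–aryl (aryl = 3,4,5-trimethoxyphenyl; O8 is the oxygen on C8). C6 (R), C7 (S) and C8 (S) are contiguous, with C7/C8 anti (methyl and hydroxyl on opposite sides of the C6–C7–C8–aryl zigzag). The fourth centre, C4 (R), is 1,3 to C6, with OMe cis to the side chain and trans to the allyl group. Fragile elements are the γ-hydroxy ketone (O8/C1), the electron-rich benzylic alcohol (ionizes in acid), the γ-methoxy enone (C4–H is vinylogously acidic), and the terminal alkene, which rules out late hydrogenation, hydroboration or ozonolysis. The real difficulty is the quaternary C6 wedged between a ketone and two acyclic stereocentres: an intermolecular C6–C7 bond would need substitution at a secondary carbon, and no single catalyst-controlled step addresses C6, C7 and C8 together. The key step exploits two hidden relationships: O8–C8–C7–C6–C1 is a γ-butyrolactone ring once C1 is written at the acid oxidation level, and C1 and C3 of the carbocycle are the carbonyl carbons of a cyclohexane-1,3-dione whose C1–C2 bond is a Claisen-condensation bond. In one sentence: 15 arises from the intramolecular Claisen condensation of keto lactone 9, which turns the lactone into the carbocycle of the bicyclic vinylogous ester 11.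

## Logic of the disconnections

**15 ⇒ 13.** No skeletal bond is cut. The C1=O/C2=C3 enone and the free O8–H are exchanged for an O8–C1 enol ether bond and a C3 carbonyl. This hides the enone, the γ-hydroxy ketone and the benzylic alcohol in one rigid bicyclic vinylogous ester, with O8 acting as its own protecting group, and it places C4 α to a ketone. The forward step must reduce C3=O in a 1,2 sense and then hydrate at C1 under acid mild enough not to ionize C8–O or lose methanol.

**13 ⇒ 12 ⇒ 11.** The O–CH3 bond and then the C4–O bond are cut. C4 is the only enolizable position of 11 because C6 is quaternary, so enolate oxygenation is regiochemically unambiguous and the precursor loses one stereocentre. The forward step needs oxygen delivery anti to the pseudoaxial allyl group on C6; the same isomer is also the thermodynamic one (equatorial OMe).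

**11 ⇒ 9 (through 10).** The C1–C2 bond is cut and the O8–C1 enol ether bond is traced back to the O8–C1 acyl bond of a lactone. The carbocycle disappears and C6, C7 and C8 all sit on a five-membered lactone, where they can be set by a cyclic template. The forward step demands that a methyl ketone enolate acylate a hindered, α-quaternary lactone carbonyl; the driving force is the formation of a 1,3-diketonate.

**9 ⇒ 8 ⇒ 7 ⇒ 5 + 6.** After a ketal/ketone exchange (9 ⇒ 8), the C6–CH2(allyl) bond and then the C6–C5 bond are cut at the lactone enolate. Both new bonds are made at primary or allylic carbons, and the quaternary centre is reduced to two enolate alkylations. The allyl group must enter second and anti to the C7 methyl group, because the target has allyl trans to C7–CH3 on the O8–C8–C7–C6–C1 ring.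

**5 ⇒ 4 ⇒ 3.** The O8–C1 acyl bond is opened and C1 is taken back to a terminal alkene carbon. The lactone becomes an acyclic homoallylic alcohol carrying only C7 and C8. The forward steps are anti-Markovnikov hydration and an oxidation that distinguishes the primary from the benzylic alcohol.

**3 ⇒ 1 + 2.** The C7–C8 bond is cut. Both acyclic stereocentres arise in one crotylboration of an aromatic aldehyde; the (E)-geometry of 2 must translate into the anti relationship, and the catalyst must select the si face of 1.

## Other disconnections considered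

**Alternative 1:** (the first that comes to mind) Cut C6–CH2(allyl) and C6–C7 at the α′-enolate of a preformed 4-methoxycyclohexenone. The forward key step would be alkylation of the kinetic lithium enolate of A1 with a C7 electrophile, in practice opening of cis-epoxide A2 at its methyl-bearing carbon, with allylation before or after.
- Structure: the C6–C7 bond would be made intermolecularly at a secondary carbon.
- Mechanism: the electron-rich aryl group directs epoxide opening to the benzylic carbon instead, and ketone enolates open epoxides poorly. The configuration of C6 would depend only on the remote C4–OMe group, with no control of the C6/C7 relationship.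
- The chosen plan makes every C–C bond at a primary, allylic or acyl carbon and sets C6 on a lactone next to C7.

**Alternative 2:** Cut only C6–CH2(allyl) and set C6 by catalyst control: zerovalent-palladium-catalysed decarboxylative asymmetric allylation of allyl β-keto ester A3 to the silyl ether A4 of the target.
- Structure: the problem moves to A3, whose C6–C7 bond still needs a β-keto ester to be alkylated by a secondary, β-oxygenated electrophile.
- Mechanism: the ligand would have to override two resident stereocentres beside the prochiral enolate.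
- Step economy: O8 needs a protecting group and C7/C8 must be made separately. In the chosen plan O8 is never protected and the template, not a catalyst, sets C6.

**Alternative 3:** (biomimetic) Cut C6–C7 and C8–O8 together: acid-promoted [3+2] cycloaddition of the cation from quinone monoketal A5 with (E)-propenylarene A6 to give bicyclic dienone A7, then conjugate reduction of the C4=C5 bond and the same reductive transposition as in the chosen route.
- This copies the presumed oxidative coupling of a propenylphenol with an allylphenol and would form two bonds and three stereocentres in one step.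
- Mechanism: both partners are achiral and the stepwise cationic process offers no handle for absolute configuration, so a racemate is expected. Attack at the unsubstituted ring positions and [5+2] closure to bicyclo[3.2.1]octanes should compete.
- Structure: the hindered α-methoxy enone C4=C5 would have to be reduced beside the allyl group.
- The chosen plan keeps the endgame of this logic (a bicyclic vinylogous ester) but reaches it as a single enantiomer.

Key step: step 7

Remark: the atom labels C1–C8 and O8 defined for 15 are used for the same atoms in all intermediates. The descriptor of the quaternary carbon changes between S and R along the route only because CIP priorities change.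

Assumption: in step 1 the (S)-configured phosphoric acid is taken to be the enantiomer that exposes the si face of the aryl aldehyde; if the sense were opposite, the (R)-acid would be used with no other change.

## Route

Step 1
Reactants: 1 3,4,5-trimethoxybenzaldehyde; 2 (E)-crotylboronic acid pinacol ester
Product: 3 (1S,2S)-2-methyl-1-(3,4,5-trimethoxyphenyl)but-3-en-1-ol
Conditions: (S)-TRIP [(S)-3,3′-bis(2,4,6-triisopropylphenyl)-1,1′-binaphthalene-2,2′-diyl hydrogen phosphate] (5 mol %), 4 Å MS, PhMe, −30 °C; then aq. NaHCO3
Reagents that add atoms: none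
Why: Chiral Brønsted acid catalysed crotylboration through a closed chair (Zimmerman–Traxler) transition state: the (E)-crotyl geometry should give the anti C7/C8 relationship, and the acid, hydrogen-bonded to a boronate oxygen and the formyl C–H, should expose the si face of 1 to give the (1S) carbinol.

Step 2
Reactants: 3 (1S,2S)-2-methyl-1-(3,4,5-trimethoxyphenyl)but-3-en-1-ol
Product: 4 (1S,2S)-2-methyl-1-(3,4,5-trimethoxyphenyl)butane-1,4-diol
Conditions: 9-BBN-H (2.2 equiv), THF, 0 → 25 °C; then NaOH, H2O2, 0 °C
Reagents that add atoms: hydrogen peroxide, OO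
Why: Anti-Markovnikov hydroboration of the only alkene by the bulky borane and oxidation of the C–B bond with retention; the free hydroxyl only consumes one equivalent of borane and no stereocentre is touched.

Step 3
Reactants: 4 (1S,2S)-2-methyl-1-(3,4,5-trimethoxyphenyl)butane-1,4-diol
Product: 5 (4S,5S)-4-methyl-5-(3,4,5-trimethoxyphenyl)oxolan-2-one
Conditions: TEMPO (10 mol %), PhI(OAc)2 (2.5 equiv), CH2Cl2, 25 °C
Reagents that add atoms: none
Why: Oxoammonium oxidation should pick the primary alcohol; the aldehyde closes to the lactol with O8 and is oxidized on to the γ-lactone (oxidative lactonization of a 1,4-diol), which fixes C7–CH3 and C8–aryl trans on the ring.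

Step 4
Reactants: 5 (4S,5S)-4-methyl-5-(3,4,5-trimethoxyphenyl)oxolan-2-one; 6 2-(2-bromoethyl)-2-methyl-1,3-dioxolane
Product: 7 (3S,4S,5S)-4-methyl-3-[2-(2-methyl-1,3-dioxolan-2-yl)ethyl]-5-(3,4,5-trimethoxyphenyl)oxolan-2-one
Conditions: LiN(i-Pr)2, THF, −78 °C; then 6, DMPU, −78 → 0 °C
Reagents that add atoms: none
Why: SN2 alkylation of the lactone lithium enolate by the primary bromide; the chain should enter trans to the C7 methyl group, but C6 is planarized again in step 5, so its configuration here is immaterial.

Step 5
Reactants: 7 (3S,4S,5S)-4-methyl-3-[2-(2-methyl-1,3-dioxolan-2-yl)ethyl]-5-(3,4,5-trimethoxyphenyl)oxolan-2-one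
Product: 8 (3S,4S,5S)-4-methyl-3-[2-(2-methyl-1,3-dioxolan-2-yl)ethyl]-3-(prop-2-en-1-yl)-5-(3,4,5-trimethoxyphenyl)oxolan-2-one
Conditions: LiN(i-Pr)2, THF, −78 °C; then allyl bromide, −78 → −40 °C
Reagents that add atoms: allyl bromide, C=CCBr
Why: Enolate alkylation that creates the quaternary centre: the enolate is planar at C6 and allyl bromide should approach anti to the adjacent C7 methyl group (1,2-induction, as usual for β-substituted butyrolactone enolates), placing allyl trans to C7–CH3 and the oxobutyl precursor cis, as the target requires.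

Step 6
Reactants: 8 (3S,4S,5S)-4-methyl-3-[2-(2-methyl-1,3-dioxolan-2-yl)ethyl]-3-(prop-2-en-1-yl)-5-(3,4,5-trimethoxyphenyl)oxolan-2-one
Product: 9 (3S,4S,5S)-4-methyl-3-(3-oxobutyl)-3-(prop-2-en-1-yl)-5-(3,4,5-trimethoxyphenyl)oxolan-2-one
Conditions: 1 M HCl, THF, 25 °C
Reagents that add atoms: water, O
Why: Acid-catalysed acetal hydrolysis; the lactone, the allyl group and the aryl ethers should be stable to dilute acid at room temperature.

Step 7
Reactants: 9 (3S,4S,5S)-4-methyl-3-(3-oxobutyl)-3-(prop-2-en-1-yl)-5-(3,4,5-trimethoxyphenyl)oxolan-2-one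
Product: 11 (2S,3S,3aS)-3-methyl-3a-(prop-2-en-1-yl)-2-(3,4,5-trimethoxyphenyl)-3,3a,4,5-tetrahydro-1-benzofuran-6(2H)-one, via hydroxy dione 10 (not isolated)
Conditions: KOt-Bu (2.2 equiv), t-BuOH/THF, 0 → 25 °C; 1 M HCl; then TsOH (cat.), PhMe, 80 °C, −H2O
Reagents that add atoms: none
Why: tert-Butoxide reversibly forms both enolates of the methyl ketone, but only the C2 (methyl-derived) enolate can reach the lactone carbonyl C1 through a six-membered transition state (6-exo-trig acyl substitution; the internal enolate would close a four-membered ring), so the C1–C2 bond forms by an intramolecular Claisen (Dieckmann-type) condensation, the closest known reaction type being the base-mediated cyclization of δ-keto esters to cyclohexane-1,3-diones. Collapse of the tetrahedral intermediate expels O8 as the C8 alkoxide and the product is at once deprotonated to the 1,3-diketonate (pKa near 5), which makes the sequence irreversible and shields the dione from retro-Claisen cleavage. On acidification hydroxy dione 10 closes the second ring by 5-exo-trig addition of O8–H to the C1 carbonyl and acid-catalysed loss of water; O8 can reach only C1 (five-membered ring), never C3, so the enol ether sits on the carbon next to the quaternary centre and the free ketone at C3. No stereocentre is created: C6 is quaternary, C7 carries no acidifying group and C8 keeps its C–O bond, so the three centres set on the lactone are carried over unchanged. The selectivities needed are intramolecular acylation over intermolecular aldol reaction (secured by the thermodynamic sink and moderate dilution) and regioselective enol ether formation (secured by ring size).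

Step 8
Reactants: 11 (2S,3S,3aS)-3-methyl-3a-(prop-2-en-1-yl)-2-(3,4,5-trimethoxyphenyl)-3,3a,4,5-tetrahydro-1-benzofuran-6(2H)-one
Product: 12 (2S,3S,3aR,5R)-5-hydroxy-3-methyl-3a-(prop-2-en-1-yl)-2-(3,4,5-trimethoxyphenyl)-3,3a,4,5-tetrahydro-1-benzofuran-6(2H)-one
Conditions: KN(SiMe3)2, THF, −78 °C; then 2-(phenylsulfonyl)-3-phenyloxaziridine; AcOH
Reagents that add atoms: 2-(phenylsulfonyl)-3-phenyloxaziridine, O=S(=O)(c1ccccc1)N1OC1c1ccccc1
Why: Enolate hydroxylation by an N-sulfonyloxaziridine: C4 is the only enolizable carbon because C6 is quaternary. In the bicycle C7 is held near the enol ether plane, so the allyl group on C6 is pseudoaxial and oxygen should be delivered to C4 anti to it, giving OH trans to allyl and cis to C7 (5R).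

Step 9
Reactants: 12 (2S,3S,3aR,5R)-5-hydroxy-3-methyl-3a-(prop-2-en-1-yl)-2-(3,4,5-trimethoxyphenyl)-3,3a,4,5-tetrahydro-1-benzofuran-6(2H)-one
Product: 13 (2S,3S,3aR,5R)-5-methoxy-3-methyl-3a-(prop-2-en-1-yl)-2-(3,4,5-trimethoxyphenyl)-3,3a,4,5-tetrahydro-1-benzofuran-6(2H)-one
Conditions: Ag2O, MeI, 4 Å MS, CH2Cl2, 25 °C, dark
Reagents that add atoms: iodomethane, CI
Why: Purdie-type O-methylation of the only free hydroxyl under nearly neutral conditions; C4 is epimerizable, but the desired isomer (equatorial OMe, trans to the pseudoaxial allyl) should also be the thermodynamic one.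

Step 10
Reactants: 13 (2S,3S,3aR,5R)-5-methoxy-3-methyl-3a-(prop-2-en-1-yl)-2-(3,4,5-trimethoxyphenyl)-3,3a,4,5-tetrahydro-1-benzofuran-6(2H)-one
Product: 15 (4R,6R)-6-[(1S,2S)-1-hydroxy-1-(3,4,5-trimethoxyphenyl)propan-2-yl]-4-methoxy-6-(prop-2-en-1-yl)cyclohex-2-en-1-one, via allylic alcohol 14 (not isolated)
Conditions: i-Bu2AlH, CH2Cl2, −78 °C; then 1 M HCl, THF, 0 °C
Reagents that add atoms: water, O
Why: Stork–Danheiser transposition: 1,2-reduction of the vinylogous ester carbonyl C3 gives 14, acid ionizes the allylic alcohol to an O8-stabilized allyl cation, and water adds at C1. The hemiketal collapses to the C1 ketone and the C2=C3 alkene and releases O8–H; C4, C6, C7 and C8 are not involved.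

## Compound list

1 | 3,4,5-trimethoxybenzaldehyde | COc1cc(C=O)cc(OC)c1OC | starting material
2 | (E)-2-(but-2-en-1-yl)-4,4,5,5-tetramethyl-1,3,2-dioxaborolane [(E)-crotylboronic acid pinacol ester] | C/C=C/CB1OC(C)(C)C(C)(C)O1 | starting material
3 | (1S,2S)-2-methyl-1-(3,4,5-trimethoxyphenyl)but-3-en-1-ol | C=C[C@H](C)[C@H](O)c1cc(OC)c(OC)c(OC)c1 | intermediate
4 | (1S,2S)-2-methyl-1-(3,4,5-trimethoxyphenyl)butane-1,4-diol | OCC[C@H](C)[C@H](O)c1cc(OC)c(OC)c(OC)c1 | intermediate
5 | (4S,5S)-4-methyl-5-(3,4,5-trimethoxyphenyl)oxolan-2-one | O=C1C[C@H](C)[C@H](O1)c2cc(OC)c(OC)c(OC)c2 | intermediate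
6 | 2-(2-bromoethyl)-2-methyl-1,3-dioxolane | CC1(CCBr)OCCO1 | starting material
7 | (3S,4S,5S)-4-methyl-3-[2-(2-methyl-1,3-dioxolan-2-yl)ethyl]-5-(3,4,5-trimethoxyphenyl)oxolan-2-one | CC3(OCCO3)CC[C@H]1[C@H](C)[C@@H](c2cc(OC)c(OC)c(OC)c2)OC1=O | intermediate
8 | (3S,4S,5S)-4-methyl-3-[2-(2-methyl-1,3-dioxolan-2-yl)ethyl]-3-(prop-2-en-1-yl)-5-(3,4,5-trimethoxyphenyl)oxolan-2-one | C=CC[C@]1([C@H](C)[C@@H](c2cc(OC)c(OC)c(OC)c2)OC1=O)CCC3(C)OCCO3 | intermediate
9 | (3S,4S,5S)-4-methyl-3-(3-oxobutyl)-3-(prop-2-en-1-yl)-5-(3,4,5-trimethoxyphenyl)oxolan-2-one | C=CC[C@]1([C@H](C)[C@@H](c2cc(OC)c(OC)c(OC)c2)OC1=O)CCC(C)=O | intermediate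
10 | (4S)-4-[(1S,2S)-1-hydroxy-1-(3,4,5-trimethoxyphenyl)propan-2-yl]-4-(prop-2-en-1-yl)cyclohexane-1,3-dione | C=CC[C@]1([C@H](C)[C@H](O)c2cc(OC)c(OC)c(OC)c2)CCC(=O)CC1=O | intermediate (not isolated)
11 | (2S,3S,3aS)-3-methyl-3a-(prop-2-en-1-yl)-2-(3,4,5-trimethoxyphenyl)-3,3a,4,5-tetrahydro-1-benzofuran-6(2H)-one | C=CC[C@@]12[C@H](C)[C@@H](c3cc(OC)c(OC)c(OC)c3)OC1=CC(=O)CC2 | intermediate
12 | (2S,3S,3aR,5R)-5-hydroxy-3-methyl-3a-(prop-2-en-1-yl)-2-(3,4,5-trimethoxyphenyl)-3,3a,4,5-tetrahydro-1-benzofuran-6(2H)-one | C=CC[C@@]12[C@H](C)[C@@H](c3cc(OC)c(OC)c(OC)c3)OC1=CC(=O)[C@H](O)C2 | intermediate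
13 | (2S,3S,3aR,5R)-5-methoxy-3-methyl-3a-(prop-2-en-1-yl)-2-(3,4,5-trimethoxyphenyl)-3,3a,4,5-tetrahydro-1-benzofuran-6(2H)-one | C=CC[C@@]12[C@H](C)[C@@H](c3cc(OC)c(OC)c(OC)c3)OC1=CC(=O)[C@H](OC)C2 | intermediate
14 | (2S,3S,3aR,5R)-5-methoxy-3-methyl-3a-(prop-2-en-1-yl)-2-(3,4,5-trimethoxyphenyl)-2,3,3a,4,5,6-hexahydro-1-benzofuran-6-ol (both C6 epimers) | C=CC[C@@]12[C@H](C)[C@@H](c3cc(OC)c(OC)c(OC)c3)OC1=CC(O)[C@H](OC)C2 | intermediate (not isolated)
15 | (4R,6R)-6-[(1S,2S)-1-hydroxy-1-(3,4,5-trimethoxyphenyl)propan-2-yl]-4-methoxy-6-(prop-2-en-1-yl)cyclohex-2-en-1-one | C=CC[C@]1([C@H](C)[C@H](O)c2cc(OC)c(OC)c(OC)c2)C[C@@H](OC)C=CC1=O | target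

## Step count and least certain steps

Total step count: 10. Longest linear sequence: 10 steps (1 → 15).

**Step 7 (key step).** Attack of the ketone enolate on the neopentyl-type, α-quaternary lactone carbonyl may be slow, so intermolecular aldol self-condensation of the methyl ketone or alkoxide-induced ring opening of the dione could outrun ring closure. In the acid stage, ionization of the electron-rich benzylic C8–O bond could cause epimerization or elimination.
Fallback (sets out from 8, returns at 11): the lactone is opened before the condensation.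
- Me2AlN(OMe)Me (from AlMe3 and MeONHMe·HCl) should convert 8 into the hydroxy N-methoxy-N-methylamide F1.
- Silylation (t-BuMe2SiOSO2CF3, 2,6-lutidine) should give the silyl ether F2.
- PPTS in aqueous acetone should release the keto amide F3.
- KN(SiMe3)2 should then effect intramolecular acylation by the amide; the chelated tetrahedral intermediate cannot revert, so work-up should give the silyloxy dione F4.
- TsOH in MeOH, then warm PhMe, should remove the silyl group and close the enol ether to 11.

**Step 4.** The SN2 reaction of the unactivated primary bromide with the lactone enolate may be sluggish, with competing E2 loss of HBr from 6 and Claisen self-condensation of the lactone.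
Fallback (sets out from 5, returns at 7): conjugate addition replaces substitution.
- LiN(i-Pr)2/t-BuMe2SiCl should give the silyl ketene acetal F8.
- TiCl4-promoted Mukaiyama–Michael addition to methyl vinyl ketone should give the keto lactone F9.
- Ketalization (ethylene glycol, TsOH, PhH, −H2O) returns to 7.

**Step 5.** Facial discrimination at the planar enolate carbon C6 may be poor, because the face anti to the C7 methyl group is the face syn to the C8 aryl group; O-allylation is a further risk.
Fallback (sets out from 7, returns at 8): ligand control is added to substrate control.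
- The potassium enolate (KN(SiMe3)2) is trapped with allyl chloroformate as the allyl enol carbonate F5.
- Decarboxylative allylation with Pd2(dba)3 (zerovalent palladium) and the t-Bu-PHOX enantiomer matched to the substrate bias should deliver the allyl group within a ligand-controlled ion pair.

**Step 8.** Oxygen transfer may occur from the wrong face of the dienolate, since the stereoelectronically preferred pseudoaxial attack is syn to the pseudoaxial allyl group. Aldol-type addition of the enolate to the sulfonimine formed from the oxidant is a further risk.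
Fallback (sets out from 11, returns at 13): thermodynamic control replaces kinetic control.
- The C4-epimeric hydroxy ketone F6 is carried through the same Ag2O/MeI methylation to the epimeric methyl ether F7.
- DBU in PhMe at 60 °C should equilibrate F7 through the enol to 13, the isomer with the equatorial methoxy group trans to the pseudoaxial allyl group.

## Further compounds

F1 | step 7 | (2S)-2-[(1S,2S)-1-hydroxy-1-(3,4,5-trimethoxyphenyl)propan-2-yl]-N-methoxy-N-methyl-4-(2-methyl-1,3-dioxolan-2-yl)-2-(prop-2-en-1-yl)butanamide | C=CC[C@](C(=O)N(C)OC)([C@H](C)[C@H](O)c1cc(OC)c(OC)c(OC)c1)CCC2(C)OCCO2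
F2 | step 7 | (2S)-2-[(1S,2S)-1-{[tert-butyl(dimethyl)silyl]oxy}-1-(3,4,5-trimethoxyphenyl)propan-2-yl]-N-methoxy-N-methyl-4-(2-methyl-1,3-dioxolan-2-yl)-2-(prop-2-en-1-yl)butanamide | C=CC[C@](C(=O)N(C)OC)([C@H](C)[C@H](O[Si](C)(C)C(C)(C)C)c1cc(OC)c(OC)c(OC)c1)CCC2(C)OCCO2
F3 | step 7 | (2S)-2-[(1S,2S)-1-{[tert-butyl(dimethyl)silyl]oxy}-1-(3,4,5-trimethoxyphenyl)propan-2-yl]-N-methoxy-N-methyl-5-oxo-2-(prop-2-en-1-yl)hexanamide | C=CC[C@](C(=O)N(C)OC)([C@H](C)[C@H](O[Si](C)(C)C(C)(C)C)c1cc(OC)c(OC)c(OC)c1)CCC(C)=O
F4 | step 7 | (4S)-4-[(1S,2S)-1-{[tert-butyl(dimethyl)silyl]oxy}-1-(3,4,5-trimethoxyphenyl)propan-2-yl]-4-(prop-2-en-1-yl)cyclohexane-1,3-dione | C=CC[C@]1([C@H](C)[C@H](O[Si](C)(C)C(C)(C)C)c2cc(OC)c(OC)c(OC)c2)CCC(=O)CC1=O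
F5 | step 5 | prop-2-en-1-yl (4S,5S)-4-methyl-3-[2-(2-methyl-1,3-dioxolan-2-yl)ethyl]-5-(3,4,5-trimethoxyphenyl)-4,5-dihydrofuran-2-yl carbonate | C=CCOC(=O)OC1=C(CCC3(C)OCCO3)[C@H](C)[C@@H](c2cc(OC)c(OC)c(OC)c2)O1
F6 | step 8 | (2S,3S,3aR,5S)-5-hydroxy-3-methyl-3a-(prop-2-en-1-yl)-2-(3,4,5-trimethoxyphenyl)-3,3a,4,5-tetrahydro-1-benzofuran-6(2H)-one | C=CC[C@@]12[C@H](C)[C@@H](c3cc(OC)c(OC)c(OC)c3)OC1=CC(=O)[C@@H](O)C2
F7 | step 8 | (2S,3S,3aR,5S)-5-methoxy-3-methyl-3a-(prop-2-en-1-yl)-2-(3,4,5-trimethoxyphenyl)-3,3a,4,5-tetrahydro-1-benzofuran-6(2H)-one | C=CC[C@@]12[C@H](C)[C@@H](c3cc(OC)c(OC)c(OC)c3)OC1=CC(=O)[C@@H](OC)C2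
F8 | step 4 | tert-butyl(dimethyl){[(4S,5S)-4-methyl-5-(3,4,5-trimethoxyphenyl)-4,5-dihydrofuran-2-yl]oxy}silane | CC(C)(C)[Si](C)(C)OC1=C[C@H](C)[C@@H](c2cc(OC)c(OC)c(OC)c2)O1
F9 | step 4 | (3S,4S,5S)-4-methyl-3-(3-oxobutyl)-5-(3,4,5-trimethoxyphenyl)oxolan-2-one | CC(=O)CC[C@H]1[C@H](C)[C@@H](c2cc(OC)c(OC)c(OC)c2)OC1=O
A1 | alternative 1 | (4R)-4-methoxy-6-(prop-2-en-1-yl)cyclohex-2-en-1-one (C6 epimers) | C=CCC1C[C@@H](OC)C=CC1=O
A2 | alternative 1 | (2S,3R)-2-methyl-3-(3,4,5-trimethoxyphenyl)oxirane (cis) | O1[C@@H](C)[C@H]1c2cc(OC)c(OC)c(OC)c2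
A3 | alternative 2 | prop-2-en-1-yl (5R)-1-[(1S,2S)-1-{[tert-butyl(dimethyl)silyl]oxy}-1-(3,4,5-trimethoxyphenyl)propan-2-yl]-5-methoxy-2-oxocyclohex-3-ene-1-carboxylate (C1 epimers) | C=CCOC(=O)C1([C@H](C)[C@H](O[Si](C)(C)C(C)(C)C)c2cc(OC)c(OC)c(OC)c2)C[C@@H](OC)C=CC1=O
A4 | alternative 2 | (4R,6R)-6-[(1S,2S)-1-{[tert-butyl(dimethyl)silyl]oxy}-1-(3,4,5-trimethoxyphenyl)propan-2-yl]-4-methoxy-6-(prop-2-en-1-yl)cyclohex-2-en-1-one | C=CC[C@]1([C@H](C)[C@H](O[Si](C)(C)C(C)(C)C)c2cc(OC)c(OC)c(OC)c2)C[C@@H](OC)C=CC1=O
A5 | alternative 3 | 4,4,5-trimethoxy-2-(prop-2-en-1-yl)cyclohexa-2,5-dien-1-one | C=CCC1=CC(OC)(OC)C(OC)=CC1=O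
A6 | alternative 3 | (E)-1,2,3-trimethoxy-5-(prop-1-en-1-yl)benzene | C/C=C/c1cc(OC)c(OC)c(OC)c1
A7 | alternative 3 | racemic 5-methoxy-3-methyl-3a-(prop-2-en-1-yl)-2-(3,4,5-trimethoxyphenyl)-3,3a-dihydro-1-benzofuran-6(2H)-one, relative configuration as in 13 (one enantiomer drawn) | C=CC[C@@]12[C@H](C)[C@@H](c3cc(OC)c(OC)c(OC)c3)OC1=CC(=O)C(OC)=C2
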